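**Retrosynthetic overview** (neolignan numbering: C7/C8/C9 is the propane chain on ring A, primed atoms belong to ring B)
1. Target ⇒ the matching methyl cinnamate. The last step turns the ring B ester into the allylic alcohol.
2. Key disconnection C7–C8: 3,4,5-trimethoxybenzaldehyde plus the 1-(aryloxy)ethyl radical released by decarboxylation of a racemic 2-aryloxypropanoic acid. A chiral chromium catalyst captures the radical and sets C7 and C8 together.
3. Aryloxy acid ⇒ syringaldehyde + 2-bromopropanoic acid (O–C8), then monomethyl malonate (C7'=C8', Knoevenagel–Doebner).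
4. Both aldehydes ⇒ syringaldehyde ⇒ 3,5-dibromo-4-hydroxybenzaldehyde ⇒ p-cresol.
5. No ring is formed. Rings A and B both come intact from p-cresol.

Assumption: the absolute sense of induction in step 6 cannot be predicted with certainty, so whichever commercial enantiomer of the ligand gives (7R,8R)-11 is used there.

**Route**

Step 1
Reactants: 1 p-cresol (4-methylphenol)
Product: 4 3,5-dibromo-4-hydroxybenzaldehyde, via 2,6-dibromo-4-methylphenol 2 (not isolated), via 2,6-dibromo-4-(dibromomethyl)phenol 3 (not isolated)
Conditions: Br2 (2.05 equiv), 1,2-dichlorobenzene, 35 °C; Br2 (2.05 equiv), 155 °C; then H2O, 100 °C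
Reagents that add atoms: bromine, BrBr; water, O
Why: Electrophilic aromatic bromination takes both positions ortho to the OH (para is blocked), the hot second charge of Br2 brominates the benzylic CH3 twice (thermal free-radical side-chain bromination), and water hydrolyses the benzal bromide to the aldehyde in one pot; no stereocentre is formed.

Step 2
Reactants: 4 3,5-dibromo-4-hydroxybenzaldehyde
Product: 5 syringaldehyde (4-hydroxy-3,5-dimethoxybenzaldehyde)
Conditions: NaOMe (5 equiv), CuCl (15 mol%), DMF/MeOH, 105 °C; then aq. HCl
Reagents that add atoms: sodium methoxide, [Na+].[O-]C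
Why: Copper-catalysed Ullmann-type methoxylation replaces both aryl bromides, while the phenoxide and the non-enolisable aldehyde tolerate NaOMe; no stereocentre is formed.

Step 3
Reactants: 5 syringaldehyde
Product: 6 3,4,5-trimethoxybenzaldehyde
Conditions: MeI (1.3 equiv), K2CO3, DMF, 40 °C
Reagents that add atoms: iodomethane, CI
Why: Williamson ether synthesis (SN2 on MeI) of the acidic phenol, with no other nucleophilic site in 5; no stereocentre is formed.

Step 4
Reactants: 5 syringaldehyde; 7 2-bromopropanoic acid (racemic)
Product: 8 2-(4-formyl-2,6-dimethoxyphenoxy)propanoic acid (racemic)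
Conditions: NaH (2.2 equiv), DMF, 0 to 70 °C; then 1 M HCl
Reagents that add atoms: none
Why: Williamson-type SN2 displacement of the secondary bromide by the weakly basic phenoxide of 5 (little E2), with the carboxylate of 7 as a spectator; C8 is formed racemic, which is harmless because it becomes a planar radical in step 6.

Step 5
Reactants: 8 2-(4-formyl-2,6-dimethoxyphenoxy)propanoic acid; 9 monomethyl malonate (3-methoxy-3-oxopropanoic acid)
Product: 10 2-{2,6-dimethoxy-4-[(E)-3-methoxy-3-oxoprop-1-enyl]phenoxy}propanoic acid (racemic at C8)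
Conditions: 9 (2 equiv), pyridine, piperidine (0.2 equiv), 90 °C
Reagents that add atoms: none
Why: Knoevenagel condensation in the Doebner modification, where the malonate half ester condenses with the aldehyde and the decarboxylative elimination gives only the (E)-cinnamate, while the aryloxypropanoic acid has no active methylene and is untouched; C8 stays racemic.

Step 6 (key step)
Reactants: 10 2-{2,6-dimethoxy-4-[(E)-3-methoxy-3-oxoprop-1-enyl]phenoxy}propanoic acid (1.5 equiv); 6 3,4,5-trimethoxybenzaldehyde
Product: 11 methyl (E)-3-(4-{[(1R,2R)-1-hydroxy-1-(3,4,5-trimethoxyphenyl)propan-2-yl]oxy}-3,5-dimethoxyphenyl)prop-2-enoate (threo, 7R,8R)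
Conditions: CrCl2 (10 mol%), 2,2'-(cyclopropane-1,1-diyl)bis(cis-3a,8a-dihydro-8H-indeno[1,2-d]oxazole) (12 mol%, its enantiomer chosen for the 7R,8R configuration of 11), Ru(bpz)3(PF6)2 (2 mol%, bpz = 2,2'-bipyrazine), 2,6-lutidine (0.5 equiv), THF/MeCN, 450 nm LED, 0 °C
Reagents that add atoms: none
Why: Proposed new method: excited Ru(bpz)3(PF6)2 oxidises the carboxylate of 10, loss of CO2 gives the secondary 1-(aryloxy)ethyl radical, divalent chromium bound to the chiral bis(oxazoline) captures it, and the resulting alkyl complex of trivalent chromium adds to the aldehyde of 6 to form C7–C8, after which 10 protonates the chromium alkoxide and the reduced photocatalyst returns trivalent to divalent chromium, so the reaction is redox-neutral; reversible Cr–C homolysis lets both C8 epimers of the alkylchromium interconvert (Curtin–Hammett), the ligand directs attack to the Si face of the aldehyde (7R), and a six-membered chelate from an ortho-methoxy oxygen to chromium holds the aryloxy group next to the forming Cr–O bond with the C8 methyl anti to the carbonyl oxygen and the C8 hydrogen beside the aldehyde aryl group, which gives 8R (threo); the photocatalyst triplet energy of about 48 kcal/mol is too low to isomerise the (E)-cinnamate; the closest known reaction types are the dual photoredox/chromium radical-polar crossover (Nozaki–Hiyama–Kishi type) additions of alpha-amino, allyl and alkyl radicals to aldehydes, their enantioselective bis(oxazoline) variants, and the CrCl2-mediated addition of redox-active esters to aldehydes.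

Step 7
Reactants: 11 methyl (E)-3-(4-{[(1R,2R)-1-hydroxy-1-(3,4,5-trimethoxyphenyl)propan-2-yl]oxy}-3,5-dimethoxyphenyl)prop-2-enoate
Product: 12 (1R,2R)-2-{4-[(E)-3-hydroxyprop-1-enyl]-2,6-dimethoxyphenoxy}-1-(3,4,5-trimethoxyphenyl)propan-1-ol (target)
Conditions: i-Bu2AlH (4 equiv), CH2Cl2, −78 °C; then aq. potassium sodium tartrate
Reagents that add atoms: none
Why: i-Bu2AlH reduces the alpha,beta-unsaturated ester by clean 1,2-reduction to the (E)-allylic alcohol (one equivalent is spent on the free OH), and the neutral work-up touches neither the aryl ethers nor the benzylic alcohol, so C7 and C8 keep their configuration.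

**Compound list**
1 | p-cresol | Cc1ccc(O)cc1 | starting material
2 | 2,6-dibromo-4-methylphenol | Cc1cc(Br)c(O)c(Br)c1 | intermediate
3 | 2,6-dibromo-4-(dibromomethyl)phenol | BrC(Br)c1cc(Br)c(O)c(Br)c1 | intermediate
4 | 3,5-dibromo-4-hydroxybenzaldehyde | O=Cc1cc(Br)c(O)c(Br)c1 | intermediate
5 | syringaldehyde | COc1cc(C=O)cc(OC)c1O | intermediate
6 | 3,4,5-trimethoxybenzaldehyde | COc1cc(C=O)cc(OC)c1OC | intermediate
7 | 2-bromopropanoic acid (racemic) | CC(Br)C(=O)O | starting material
8 | 2-(4-formyl-2,6-dimethoxyphenoxy)propanoic acid (racemic) | CC(Oc1c(OC)cc(C=O)cc1OC)C(=O)O | intermediate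
9 | monomethyl malonate | COC(=O)CC(=O)O | starting material
10 | 2-{2,6-dimethoxy-4-[(E)-3-methoxy-3-oxoprop-1-enyl]phenoxy}propanoic acid (racemic) | CC(Oc1c(OC)cc(/C=C/C(=O)OC)cc1OC)C(=O)O | intermediate
11 | methyl (E)-3-(4-{[(1R,2R)-1-hydroxy-1-(3,4,5-trimethoxyphenyl)propan-2-yl]oxy}-3,5-dimethoxyphenyl)prop-2-enoate | COc1cc([C@@H](O)[C@@H](C)Oc2c(OC)cc(/C=C/C(=O)OC)cc2OC)cc(OC)c1OC | intermediate
12 | (1R,2R)-2-{4-[(E)-3-hydroxyprop-1-enyl]-2,6-dimethoxyphenoxy}-1-(3,4,5-trimethoxyphenyl)propan-1-ol | COc1cc([C@@H](O)[C@@H](C)Oc2c(OC)cc(/C=C/CO)cc2OC)cc(OC)c1OC | target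

**Step count**
- Total steps: 7.
- Longest linear sequence: 6 (steps 1, 2, 4, 5, 6, 7).

**Steps most likely to fail**

*Step 6.* Possible failures are:
- a diastereomer ratio or ee that is too low, or one that favours the erythro isomer;
- protonolysis of the alkylchromium to the ethyl ether;
- sequestration of divalent chromium by carboxylate.

The fallback sets out from 10 and 6 and comes back at 11. It keeps C7–C8 as a radical coupling but moves all stereocontrol to a polar reduction.
- Acid 10 is condensed with N-hydroxyphthalimide (DIC, DMAP, CH2Cl2) to 1,3-dioxoisoindolin-2-yl 2-{2,6-dimethoxy-4-[(E)-3-methoxy-3-oxoprop-1-enyl]phenoxy}propanoate F1.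
- An N-aryl thiazolium carbene (10 mol%, Cs2CO3, DMSO, 60 °C) converts 6 into its Breslow enolate. This enolate reduces F1 by single-electron transfer. The resulting ketyl and 1-(aryloxy)ethyl radicals recombine to give racemic methyl (E)-3-(3,5-dimethoxy-4-{[1-oxo-1-(3,4,5-trimethoxyphenyl)propan-2-yl]oxy}phenyl)prop-2-enoate F2.
- Asymmetric transfer hydrogenation with dynamic kinetic resolution (RuCl(p-cymene)[(S,S)-TsDPEN], HCO2H/Et3N, 40 °C) then gives 11. The base racemises the acidic C8. The outer-sphere hydride transfer cannot chelate, so it follows the Felkin–Anh model (threo). The catalyst selects the face that gives 7R.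

*Step 4.* The di-ortho-substituted, electron-poor phenoxide may be too slow toward a secondary alpha-bromo carboxylate. The fallback sets out from 5 and comes back at 8.
- A Mitsunobu reaction of 5 with racemic methyl lactate (PPh3, DIAD, THF) suits this acidic phenol. It gives methyl 2-(4-formyl-2,6-dimethoxyphenoxy)propanoate F3.
- LiOH in THF/H2O saponifies F3 to 8.

*Step 1.* The hot side-chain bromination may give tar or incomplete dibromination on a laboratory scale. The fallback sets out from 1 and comes back at 5, so the benzylic carbon is oxidised after the methoxy groups are in place.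
- Compound 1 is brominated only on the ring (Br2, AcOH, 20 °C) and 2 is isolated.
- NaOMe/CuCl in DMF/MeOH converts 2 into 2,6-dimethoxy-4-methylphenol F4.
- Base-mediated aerobic oxidation (Co(OAc)2, NaOH, O2, MeOH, 60 °C) proceeds through the para-quinone methide and turns the methyl group of F4 into the aldehyde of 5.

**Further compounds**
F1 | step 6 | 1,3-dioxoisoindolin-2-yl 2-{2,6-dimethoxy-4-[(E)-3-methoxy-3-oxoprop-1-enyl]phenoxy}propanoate (racemic) | CC(Oc1c(OC)cc(/C=C/C(=O)OC)cc1OC)C(=O)ON1C(=O)c2ccccc2C1=O
F2 | step 6 | methyl (E)-3-(3,5-dimethoxy-4-{[1-oxo-1-(3,4,5-trimethoxyphenyl)propan-2-yl]oxy}phenyl)prop-2-enoate (racemic) | COc1cc(C(=O)C(C)Oc2c(OC)cc(/C=C/C(=O)OC)cc2OC)cc(OC)c1OC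
F3 | step 4 | methyl 2-(4-formyl-2,6-dimethoxyphenoxy)propanoate (racemic) | CC(Oc1c(OC)cc(C=O)cc1OC)C(=O)OC
F4 | step 1 | 2,6-dimethoxy-4-methylphenol | Cc1cc(OC)c(O)c(OC)c1
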